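Compare the two rates at the first moment, earlier than the first reading of the runs, for the flask below. Assume that partner turns substrate into target and other conformer into isomer of the product A.

| flask | substrate | partner | other conformer | remark | time |
|---|---|---|---|---|---|
| elm | 0.10 M | 0.35 M | 0.10 M | run made earlier |  |
| birch | 0.10 M | 0.55 M | 0.10 M | run made earlier |  |
| flask | 0.10 M | 0.250 M | 0.100 M |  | 15 d |

| run | time / d | target / % | isomer of the product A / % |
|---|---|---|---|
| elm | 0.625 | 25 | 10 |
| elm | 1.25 | 22 | 9 |
| elm | 2.08 | 20 | 9 |
| elm | 3.00 | 19 | 8 |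
| elm | 5.00 | 17 | 8 |
| elm | 10.0 | 14 | 8 |
| birch | 1.67 | 28 | 15 |
| birch | 3.00 | 22 | 12 |
| birch | 5.00 | 23 | 14 |
| birch | 6.00 | 24 | 13 |
| birch | 8.00 | 23 | 10 |
| birch | 10.0 | 23 | 11 |

(scatter of a reading: 1.5 percentage points)

1. ratio of target to isomer of the product A at 10 min
2. ratio of target to isomer of the product A at 8.0 h
3. ratio of target to isomer of the product A at 15 d
4. which of target and isomer of the product A there is more of at 15 d



Build a ladder from the fastest rung to the slowest. On the first rung, assume that each product takes one partner and that the two forms react alike, so that [partner] cancels. The ratio of target to isomer of the product A then starts at the charge ratio, [substrate]/[other conformer] as charged, 1.00 in this flask, the selectivity factor being taken as one. The time 10 min comes well before the first elm reading at 0.625 d, so put the ratio at 10 min near 1.00.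

On the second rung, elm has the same charge ratio but reads 2.50 at 0.625 d, so the comparison has drifted towards target by then. Take that reading for 8.0 h, assuming the drift is over by that time.

On the slowest rung, elm's target sinks from 25 % to 14 % by 10.0 d, while its isomer of the product A goes from 10 % to 8 %. The ratio then reads 1.75, which you carry to 15 d, with target ahead.

The forecast gives 2.6 (from 1.8 to 3.6) at 10 min, 2.5 (from 1.9 to 3.1) at 8.0 h and 1.8 (from 1.3 to 2.3) at 15 d, with target ahead. It parts from your reckoning at 10 min, and it says itself that “nothing was measured before 0.6 d, so 10 min is an extrapolation”.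

The flask gives 1.01 at 10 min, 2.65 at 8.0 h and 1.91 at 15 d, with target ahead at 15 d, at 11.5 % against 6.02 % of isomer of the product A.

    substrate ⇌ other conformer (K = 0.0130, k = 1.15 × 10⁻⁶ s⁻¹)
    substrate + partner → target (k = 7.41 × 10⁻⁵ M⁻¹ s⁻¹)
    partner + other conformer → isomer of the product A (k = 7.68 × 10⁻⁵ M⁻¹ s⁻¹)
    partner → decomposed reagent (k = 4.77 × 10⁻⁵ s⁻¹)
    target ⇌ isomer of the product B (K = 0.780, k = 3.04 × 10⁻⁶ s⁻¹)

The forecast holds at 8.0 h and 15 d but stands a factor 2.57 too high at 10 min, where the flask's ratio lies beside the charge ratio 1.00 before climbing to 2.65 at 8.0 h. Now charge a neighbouring flask with 0.025 M of other conformer. Its charge ratio is 4.00, and at 10 min it gives 3.98. Its ratio then stands at 7.81 at 8.0 h and 5.53 at 15 d, when it holds 2.62 % of isomer of the product A.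

The readings stem from a simulated flask from invented constants; scatter was added.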